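**Strategy.** Everything rests on cutting ring C of the lower unit (L) at two bonds, C4(L)–C4a(L) and O1(L)–C2(L). Its O1–C2(aryl)–C3(OH)–C4(OH) array, with the 2,3-trans-3,4-cis pattern, is a trans-epoxy aldehyde in disguise, and the adjoining C4a–H and O1–H of ring A(L) are a phenol. The key step joins the two in a Ti(OiPr)4-mediated [3+3] annulation: it makes both bonds, closes the last ring and relays the catalytically set C3 to C4 and C2. Its precursor is the upper flavan-3-ol that already carries the open resorcinol ring at C4(U), compound 10, whose own ring C is built with the same epoxy aldehyde 4.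

Key step: step 5

Notation: (U) and (L) mark atoms of the upper and the lower flavan unit; the β face of a ring C is the face of its 3-OH. The target is 2,3-trans-3,4-cis in both units, (2R,3S,4S) each.

Assumption: the (R)-configured prolinol silyl ether of step 2 gives the (2R,3S)-epoxide, as it does with cinnamaldehyde; if the sense were opposite, its enantiomer would be used.

Step 1
Reactants: 1 3,4-bis(benzyloxy)benzaldehyde; 2 (triphenylphosphoranylidene)acetaldehyde
Product: 3 (2E)-3-[3,4-bis(benzyloxy)phenyl]prop-2-enal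
Conditions: 2 (1.2 equiv), toluene, 90 °C
Reagents that add atoms: none
Why: Wittig olefination with a formyl-stabilized ylide should give the (E)-enal; no stereocentre is formed.

Step 2
Reactants: 3 (2E)-3-[3,4-bis(benzyloxy)phenyl]prop-2-enal
Product: 4 (2R,3S)-3-[3,4-bis(benzyloxy)phenyl]oxirane-2-carbaldehyde
Conditions: (R)-2-{bis[3,5-bis(trifluoromethyl)phenyl](trimethylsilyloxy)methyl}pyrrolidine (10 mol%), 35% aq. H2O2 (1.3 equiv), CH2Cl2, 23 °C; used at once
Reagents that add atoms: hydrogen peroxide, OO
Why: Iminium–enamine organocatalytic epoxidation, in which H2O2 adds to C3 of the iminium ion on the face left open by the diaryl(silyloxy)methyl group and the enamine then closes on oxygen, should set both centres of the trans-epoxide as (2R,3S).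

Step 3
Reactants: 5 3-(benzyloxy)phenol; 4 (2R,3S)-3-[3,4-bis(benzyloxy)phenyl]oxirane-2-carbaldehyde
Product: 7 (2R,3S,4S)-7-(benzyloxy)-2-[3,4-bis(benzyloxy)phenyl]chromane-3,4-diol, via anti-epoxy alcohol 6 (not isolated)
Conditions: Ti(OiPr)4 (1.05 equiv), toluene, 25 °C, i-PrOH evaporated; CH2Cl2, 4 (1.1 equiv), −30 → 25 °C; aq. potassium sodium tartrate
Reagents that add atoms: none
Why: Proposed new method: the aryloxytitanium triisopropoxide of 5 should add through its ortho carbon para to OBn to the aldehyde of 4 in a six-membered titanium-bridged transition state, in the Felkin–Anh (anti) sense because this tetravalent titanium aryloxide is not expected to chelate the epoxide oxygen, and the titanium 2,3-epoxy alkoxide 6 should then be opened 6-endo by the phenolic oxygen at the electron-rich benzylic carbon with inversion, so that C3 comes from 4, C4 (OH cis to 3-OH) from the addition and C2 (aryl trans to 3-OH) from the opening; the closest known types are the ortho-selective hydroxyalkylation of titanium and magnesium phenoxides with α-alkoxy aldehydes and the Ti(OiPr)4-mediated C3-selective opening of 2,3-epoxy alcohols.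

Step 4
Reactants: 7 (2R,3S,4S)-7-(benzyloxy)-2-[3,4-bis(benzyloxy)phenyl]chromane-3,4-diol; 8 resorcinol
Product: 10 (2R,3S,4S)-7-(benzyloxy)-2-[3,4-bis(benzyloxy)phenyl]-4-(2,4-dihydroxyphenyl)chroman-3-ol, via mixed titanate 9 (not isolated)
Conditions: Ti(OiPr)4 (1.0 equiv), 8 (1.2 equiv), toluene, 25 °C, i-PrOH evaporated; CH2Cl2, TiCl4 (0.2 equiv), −40 → 0 °C; aq. potassium sodium tartrate
Reagents that add atoms: none
Why: Proposed new method: ligand exchange should put the cis-3,4-diolate of 7 and one resorcinol oxygen on the same titanium (9), the Lewis acid then ionizes the benzylic C4–O bond (cation stabilized by O1 and 7-OBn), and the aryloxide, still anchored through O3 on the β face, delivers its ortho carbon (para to the second OH) to C4 in a seven-membered cyclic transition state, which sets C4 with the new aryl group cis to 3-OH; the closest known types are the syn-selective ortho-C-alkylation of aryl borates by aryl-substituted epoxides and the 3,4-cis coupling of flavan-3-ols through a temporary tether on O3 (Lewis-acid-catalysed intramolecular Friedel–Crafts alkylation).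

Step 5
Reactants: 10 (2R,3S,4S)-7-(benzyloxy)-2-[3,4-bis(benzyloxy)phenyl]-4-(2,4-dihydroxyphenyl)chroman-3-ol; 4 (2R,3S)-3-[3,4-bis(benzyloxy)phenyl]oxirane-2-carbaldehyde
Product: 12 penta-O-benzyl ether of the target, via anti-epoxy alcohol 11 (not isolated)
Conditions: Ti(OiPr)4 (2.2 equiv), THF–toluene, 25 °C, i-PrOH evaporated; CH2Cl2, 4 (1.2 equiv), −30 → 25 °C; aq. potassium sodium tartrate
Reagents that add atoms: none
Why: Proposed new method: Ti(OiPr)4 should turn the unhindered phenol O1(L)–H of 10 into an aryloxytitanium triisopropoxide, whose ortho carbon C4a(L) adds to the aldehyde of 4 through a six-membered titanium-bridged transition state to give the titanium 2,3-epoxy alkoxide 11; the same titanium then activates the epoxide by chelation with O4(L), and O1(L) opens it at the benzylic carbon. The closest known reaction types are the ortho-selective hydroxyalkylation of titanium and magnesium phenoxides with α-alkoxy aldehydes and the Ti(OiPr)4-mediated C3-selective opening of 2,3-epoxy alcohols, here merged on an α,β-epoxy aldehyde. Ring C(L) is closed in the 6-endo-tet mode, by attack of O1(L) on the epoxide carbon that carries the 3,4-bis(benzyloxy)phenyl group. C3(L) is carried over unchanged from 4 (set by the catalyst in step 2), C4(L) is set by Felkin–Anh addition anti to the epoxide C–O bond of the non-chelated aldehyde (4-OH cis to 3-OH), and C2(L) by inversion at the benzylic epoxide carbon (2-aryl trans to 3-OH). The step needs site selectivity for C4a(L), secured because only ring A(L) bears free phenols (7-O(U) is benzylated) and C4a(L) is ortho to O1(L) and para to 7-OH(L) while C8(L) is flanked by two oxygens; it needs 6-endo over 5-exo opening, secured by the electron-rich benzylic carbon; and the new benzylic 4-OH must not ionize, hence low temperature and no protic acid.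

Step 6
Reactants: 12 penta-O-benzyl ether of the target
Product: 13 target (CNP0280090.1)
Conditions: H2 (1 atm), Pd(OH)2 on carbon, THF–MeOH, 25 °C; filtration, chromatography on Sephadex LH-20
Reagents that add atoms: none
Why: Hydrogenolysis of the five aryl benzyl ethers under neutral conditions should be faster than cleavage of the benzylic C2–O1 bonds and of the free benzylic 4-OH(L), and no stereocentre is touched.

**Compound list**

1 | 3,4-bis(benzyloxy)benzaldehyde | O=Cc1ccc(OCc2ccccc2)c(OCc2ccccc2)c1 | starting material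
2 | (triphenylphosphoranylidene)acetaldehyde | O=CC=P(c1ccccc1)(c1ccccc1)c1ccccc1 | starting material
3 | (2E)-3-[3,4-bis(benzyloxy)phenyl]prop-2-enal | O=C/C=C/c1ccc(OCc2ccccc2)c(OCc2ccccc2)c1 | intermediate
4 | (2R,3S)-3-[3,4-bis(benzyloxy)phenyl]oxirane-2-carbaldehyde (trans-epoxide) | O=C[C@@H]1O[C@H]1c1ccc(OCc2ccccc2)c(OCc2ccccc2)c1 | intermediate
5 | 3-(benzyloxy)phenol | Oc1cccc(OCc2ccccc2)c1 | starting material
6 | (S)-[4-(benzyloxy)-2-hydroxyphenyl]{(2S,3S)-3-[3,4-bis(benzyloxy)phenyl]oxiran-2-yl}methanol, anti adduct, present as its titanium alkoxide | Oc1cc(OCc2ccccc2)ccc1[C@H](O)[C@@H]1O[C@H]1c1ccc(OCc2ccccc2)c(OCc2ccccc2)c1 | intermediate (not isolated)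
7 | (2R,3S,4S)-7-(benzyloxy)-2-[3,4-bis(benzyloxy)phenyl]chromane-3,4-diol (2,3-trans-3,4-cis) | O(Cc1ccccc1)c1ccc2c(c1)O[C@H](c1ccc(OCc3ccccc3)c(OCc3ccccc3)c1)[C@@H](O)[C@H]2O | intermediate
8 | resorcinol (benzene-1,3-diol) | Oc1cccc(O)c1 | starting material
9 | mixed titanate: titanium bound to O3 and O4 of 7 (five-membered ring on the β face), to one oxygen of resorcinol and to one isopropoxide | O(Cc1ccccc1)c1ccc2c(c1)O[C@H](c1ccc(OCc3ccccc3)c(OCc3ccccc3)c1)[C@H]1O[Ti](OC(C)C)(Oc3cccc(O)c3)O[C@@H]21 | intermediate (not isolated)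
10 | (2R,3S,4S)-7-(benzyloxy)-2-[3,4-bis(benzyloxy)phenyl]-4-(2,4-dihydroxyphenyl)chroman-3-ol (2,3-trans-3,4-cis) | O(Cc1ccccc1)c1ccc2c(c1)O[C@H](c1ccc(OCc3ccccc3)c(OCc3ccccc3)c1)[C@@H](O)[C@H]2c1ccc(O)cc1O | intermediate
11 | (2R,3S,4S)-7-(benzyloxy)-2-[3,4-bis(benzyloxy)phenyl]-4-{5-[(S)-{(2S,3S)-3-[3,4-bis(benzyloxy)phenyl]oxiran-2-yl}(hydroxy)methyl]-2,4-dihydroxyphenyl}chroman-3-ol, present as its titanium alkoxide | O(Cc1ccccc1)c1ccc2c(c1)O[C@H](c1ccc(OCc3ccccc3)c(OCc3ccccc3)c1)[C@@H](O)[C@H]2c1cc([C@H](O)[C@@H]3O[C@H]3c3ccc(OCc4ccccc4)c(OCc4ccccc4)c3)c(O)cc1O | intermediate (not isolated)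
12 | (2R,3S,4S)-6-{(2R,3S,4S)-7-(benzyloxy)-2-[3,4-bis(benzyloxy)phenyl]-3-hydroxychroman-4-yl}-2-[3,4-bis(benzyloxy)phenyl]chromane-3,4,7-triol (the target with benzyl ethers on 7-O(U) and on both catechol rings B) | O(Cc1ccccc1)c1ccc2c(c1)O[C@H](c1ccc(OCc3ccccc3)c(OCc3ccccc3)c1)[C@@H](O)[C@H]2c1cc2c(cc1O)O[C@H](c1ccc(OCc3ccccc3)c(OCc3ccccc3)c1)[C@@H](O)[C@H]2O | intermediate
13 | (2R,3S,4S)-2-(3,4-dihydroxyphenyl)-6-[(2R,3S,4S)-2-(3,4-dihydroxyphenyl)-3,7-dihydroxychroman-4-yl]chromane-3,4,7-triol | Oc1ccc2c(c1)O[C@H](c1ccc(O)c(O)c1)[C@@H](O)[C@H]2c1cc2c(cc1O)O[C@H](c1ccc(O)c(O)c1)[C@@H](O)[C@H]2O | target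

**Total step count:** 6. **Longest linear sequence:** 6 (steps 1 to 6; compound 4 enters a second time in step 5).

**Steps most likely to fail**

1. Step 5 (key step). The aryloxide may attack the labile benzylic epoxide of 4 before the aldehyde. The addition may lose site selectivity (C8(L)) or follow the chelated, syn sense. The new benzylic 4-OH(L), para to a free phenol, may ionize on titanium and condense further. Fallback, known chemistry, ring C(L) still closed last but as an alkene: it sets out from 10 and the enal 3. Condensation with PhB(OH)2 and propionic acid in toluene at reflux (ortho-quinone methide, then oxa-6π electrocyclization) should give the flav-3-ene F1 together with its epimer at C2(L), the flav-3-ene F2. Dihydroxylation of the mixture with OsO4 (cat.) and N-methylmorpholine N-oxide, anti to the 2-aryl group, should give 12 from F1 and the diastereomeric triol F3 from F2, which is removed by chromatography. The fallback comes back to the route at 12; its price is that C2(L) is not controlled.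

2. Step 4. The ionized flavan-4-yl cation may be captured outside the titanium template, from the α face, which gives the 3,4-trans epimer. Compound 7 may also condense with itself through C6 of its ring A, or resorcinol may react at C2. Fallback, known chemistry without template: it sets out from 7. BF3·OEt2-catalysed Friedel–Crafts condensation with a large excess of 8 in dioxane–CH2Cl2 at 0 °C should give 10 together with its C4 epimer, the 3,4-trans adduct F4, and the two are separated by chromatography. It comes back to the route at 10.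

3. Step 3. The Lewis acid may open or rearrange the electron-rich epoxide of 4 (Meinwald-type rearrangement) before the addition. The addition may take the chelated course and give the 4-epimer. The ortho-hydroxybenzyl titanate 6 may be arylated a second time at C4. Fallback, known chemistry from the chiral pool: it sets out not from a numbered compound but from commercial (+)-fustin F5, which replaces 4 and 5 for this compound only. Benzylation of the three phenols (BnBr, K2CO3, DMF, 25 °C) should give tri-O-benzylfustin F6. Reduction with LiBH(s-Bu)3 (2.2 equiv, THF, −78 °C), by equatorial hydride attack trans to the 3-oxygen, should give the axial 4-OH cis to 3-OH. It comes back to the route at 7.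

**Further compounds**

F1 | step 5 | (2R,3S,4S)-7-(benzyloxy)-2-[3,4-bis(benzyloxy)phenyl]-4-{(2S)-2-[3,4-bis(benzyloxy)phenyl]-7-hydroxy-2H-chromen-6-yl}chroman-3-ol | O(Cc1ccccc1)c1ccc2c(c1)O[C@H](c1ccc(OCc3ccccc3)c(OCc3ccccc3)c1)[C@@H](O)[C@H]2c1cc2c(cc1O)O[C@H](c1ccc(OCc3ccccc3)c(OCc3ccccc3)c1)C=C2
F2 | step 5 | (2R,3S,4S)-7-(benzyloxy)-2-[3,4-bis(benzyloxy)phenyl]-4-{(2R)-2-[3,4-bis(benzyloxy)phenyl]-7-hydroxy-2H-chromen-6-yl}chroman-3-ol | O(Cc1ccccc1)c1ccc2c(c1)O[C@H](c1ccc(OCc3ccccc3)c(OCc3ccccc3)c1)[C@@H](O)[C@H]2c1cc2c(cc1O)O[C@@H](c1ccc(OCc3ccccc3)c(OCc3ccccc3)c1)C=C2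
F3 | step 5 | (2S,3R,4R)-6-{(2R,3S,4S)-7-(benzyloxy)-2-[3,4-bis(benzyloxy)phenyl]-3-hydroxychroman-4-yl}-2-[3,4-bis(benzyloxy)phenyl]chromane-3,4,7-triol | O(Cc1ccccc1)c1ccc2c(c1)O[C@H](c1ccc(OCc3ccccc3)c(OCc3ccccc3)c1)[C@@H](O)[C@H]2c1cc2c(cc1O)O[C@@H](c1ccc(OCc3ccccc3)c(OCc3ccccc3)c1)[C@H](O)[C@@H]2O
F4 | step 4 | (2R,3S,4R)-7-(benzyloxy)-2-[3,4-bis(benzyloxy)phenyl]-4-(2,4-dihydroxyphenyl)chroman-3-ol | O(Cc1ccccc1)c1ccc2c(c1)O[C@H](c1ccc(OCc3ccccc3)c(OCc3ccccc3)c1)[C@@H](O)[C@@H]2c1ccc(O)cc1O
F5 | step 3 | (+)-fustin, (2R,3R)-2-(3,4-dihydroxyphenyl)-3,7-dihydroxychroman-4-one | Oc1ccc2c(c1)O[C@H](c1ccc(O)c(O)c1)[C@@H](O)C2=O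
F6 | step 3 | (2R,3R)-7-(benzyloxy)-2-[3,4-bis(benzyloxy)phenyl]-3-hydroxychroman-4-one | O(Cc1ccccc1)c1ccc2c(c1)O[C@H](c1ccc(OCc3ccccc3)c(OCc3ccccc3)c1)[C@@H](O)C2=O
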